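(All runs were generated by integration from invented constants, and the scatter is random.)

| flask | starting complex | incoming ligand | leaving ligand | remark | time |
|---|---|---|---|---|---|
| north-east | 5 mM | 0.93 equiv | 0.50 equiv | run made earlier |  |
| south-west | 5 mM | 1.8 equiv | 0.50 equiv | run made earlier |  |
| dawn | 5.0 mM | 1.20 equiv | 0.500 equiv |  | 12 min |
| summer | 5.0 mM | 1.50 equiv | 0.500 equiv |  | 12 min |
| noon | 5.0 mM | 2.00 equiv | 0.500 equiv |  | 12 min |

- north-east (time / min: complex with one exchanged / %, complex with two exchanged / %): 1.50: 48, 1; 3.00: 44, 1; 5.00: 42, 3; 6.00: 33, 0; 8.00: 31, 0
- south-west (time / min: complex with one exchanged / %, complex with two exchanged / %): 0.667: 62, 4; 1.33: 59, 3; 2.50: 48, 5; 4.00: 38, 1; 8.00: 22, 0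

(readings scatter by 2 percentage points)

- the numbers in the tables scatter by 2 percentage points (one standard deviation)

- final complex with one exchanged, as a percentage of the starting complex charged, for each flask in turn (dawn, summer, noon)

**Easy step.** The south-west run starts high, at 62 % complex with one exchanged by 0.667 min, and then it fades. So I work with the fraction left, not the amount made.

**Fade constant.** In the south-west run, c(complex with one exchanged) falls from 59 % at 1.33 min to 22 % at 8.00 min. The logarithm of that ratio, over the time between, gives 0.148 /min. I call this the fade constant, a pseudo-first-order constant for that ligand charge. The fraction left after a time is then the exponential of minus constant times time.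

**First doubt.** Does the fade scale with the incoming ligand? If it does, the north-east run keeps 0.609 of its reading between 1.50 min and 8.00 min. The readings show 0.646. With a scatter of 2 percentage points on a reading of 31 %, the two agree, so I scale the constant by the charge.

**My estimate.** I need a starting level near 1.50 min. I draw a straight line in charge through the two runs, taking the south-west reading at 1.33 min as if it stood there. For noon this is an extrapolation. Multiplying by the fraction left gives 18.3 % for dawn, 15.1 % for summer and 11.0 % for noon.

**Second doubt.** I carry the constant past the last reading at 8.00 min. But the fade probably uses up incoming ligand, and then it should slow. So I expect my figures to be low.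

**The forecast.** It gives 22 %, 20 % and 15 % for dawn, summer and noon, each above mine, in the same order. Its words: “More ligand gives a higher early peak but a lower value at 12 min.”

**The flasks.** They give 23.9 %, 21.1 % and 15.7 %, and the forecast holds within its margin.

    starting complex + incoming ligand ⇌ leaving ligand + complex with one exchanged (K = 4.01, k = 9.88 /M/s)
    complex with one exchanged + incoming ligand ⇌ leaving ligand + complex with two exchanged (K = 0.886, k = 0.878 /M/s)
    complex with two exchanged → over-reaction product (k = 0.0387 /s)

**Fraction kept.** From 6.00 min to 12.0 min, summer keeps 0.640 of its complex with one exchanged, more than the 0.477 from the fade constant. The fade in summer has two causes acting together: the back reaction of leaving ligand with complex with one exchanged, and the reaction of complex with two exchanged to over-reaction product. Summer ends at 21.1 %. With the back reaction taken away it ends at 57.9 %, and with the over-reaction step taken away at 51.0 %.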